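## Retrosynthetic overview

1. The vanillate ester is attached last: Yamaguchi acylation of the free ring hydroxyl at C4 (octahydroazulene numbering) with O-silylated vanillic acid, then global desilylation.
2. The seven-membered ring is formed last, on a preformed cyclopentane, by ring-closing metathesis of a vinyl carbinol arm with an isopropenyl carbinol arm (C5=C6). The C7 carbinol comes from a CBS reduction of an isopropenyl ketone built on an aldehyde unmasked from an allyl group.
3. The tertiary isopropyl carbinol comes from isopropyl Grignard addition to the cyclopentanone, anti to the neighbouring side chain.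
4. Key C–C bond (ring carbon C3a to carbinol carbon C4): intermolecular anti-selective boron aldol of a regiodefined cyclopentanone enolate with 3-(trimethylsilyl)propynal.
5. The five-membered ring is bought as 3-ethoxycyclopentenone. Allyl Grignard addition with carbonyl transposition, then copper-catalysed asymmetric conjugate methylation with enolate trapping, give the quaternary carbon and the enolate.

Assumption: the sense of induction in step 2 is fixed by the choice of ligand antipode, and the antipode that gives the (3R) enol silane is used; all later stereocentres follow from it or from named reagent antipodes.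

## Route

Step 1
Reactants: 1 3-ethoxycyclopent-2-en-1-one; 2 allylmagnesium bromide
Product: 4 3-(prop-2-en-1-yl)cyclopent-2-en-1-one, via magnesium alkoxide adduct 3 (not isolated)
Conditions: THF, 0 °C; then 1 M HCl, 0 °C
Reagents that add atoms: water, O
Why: Stork–Danheiser sequence in which 1,2-addition of the Grignard reagent to the vinylogous ester and acid hydrolysis of the enol ether (loss of ethanol) transpose the carbonyl and give the 3-substituted enone, with no stereocentre formed.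

Step 2
Reactants: 4 3-allylcyclopentenone; 5 trimethylaluminium
Product: 7 triethyl{[(3R)-3-methyl-3-(prop-2-en-1-yl)cyclopent-1-en-1-yl]oxy}silane, via dimethylaluminium enolate 6 (not isolated)
Conditions: Me3Al (1.5 equiv), Cu(O2CC4H3S) (copper thiophene-2-carboxylate, 5 mol %), O,O′-(biphenyl-2,2′-diyl) N,N-bis[1-(naphthalen-2-yl)ethyl]phosphoramidite (10 mol %), Et2O, −30 °C; then Et3SiOTf, THF, −30 → 0 °C
Reagents that add atoms: triethylsilyl trifluoromethanesulfonate, CC[Si](CC)(CC)OS(=O)(=O)C(F)(F)F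
Why: Copper-catalysed asymmetric conjugate addition puts the methyl group on the β-carbon and sets the quaternary stereocentre under ligand control, and O-silylation of the aluminium enolate locks the enolate on the side of the quaternary carbon.

Step 3
Reactants: 7 silyl enol ether; 8 3-(trimethylsilyl)prop-2-ynal
Product: 12 (2S,3R)-2-[(1R)-1-hydroxy-3-(trimethylsilyl)prop-2-yn-1-yl]-3-methyl-3-(prop-2-en-1-yl)cyclopentan-1-one, via lithium enolate 9 (not isolated), via dibutylboron enolate 10 (not isolated), via dibutylboron aldolate 11 (not isolated)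
Conditions: MeLi, THF, 0 °C; n-Bu2BOTf, −78 °C; 8, −78 → −40 °C; then pH 7 buffer, MeOH, 30% H2O2, 0 °C
Reagents that add atoms: none
Why: Intermolecular boron aldol reaction in which silicon–lithium–boron exchange keeps the enolate regiochemistry, the ring-locked E-enolate reacts through a Zimmerman–Traxler chair to give the anti aldol (1R carbinol), and the aldehyde approaches the enolate face anti to the larger allyl group, which sets C2 as S (side chain cis to methyl).

Step 4
Reactants: 12 aldol adduct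
Product: 13 (2S,3R)-3-methyl-3-(prop-2-en-1-yl)-2-[(1R)-1-(triethylsilyloxy)-3-(trimethylsilyl)prop-2-yn-1-yl]cyclopentan-1-one
Conditions: Et3SiOTf, 2,6-lutidine, CH2Cl2, −78 °C
Reagents that add atoms: triethylsilyl trifluoromethanesulfonate, CC[Si](CC)(CC)OS(=O)(=O)C(F)(F)F
Why: Silyl ether formation with a silyl triflate at low temperature protects the propargylic hydroxyl without retro-aldol cleavage or β-elimination and touches no stereocentre.

Step 5
Reactants: 13 silyl-protected aldol; 14 isopropylmagnesium chloride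
Product: 16 (1R,2S,3R)-3-methyl-1-(propan-2-yl)-3-(prop-2-en-1-yl)-2-[(1R)-1-(triethylsilyloxy)-3-(trimethylsilyl)prop-2-yn-1-yl]cyclopentan-1-ol, via chloromagnesium alkoxide 15 (not isolated)
Conditions: i-PrMgCl, LaCl3·2LiCl, THF, 0 °C
Reagents that add atoms: none
Why: Lanthanum-promoted Grignard 1,2-addition suppresses enolisation and reduction, and the isopropyl group enters the carbonyl face anti to the bulky C2 side chain, so the new tertiary hydroxyl is cis to that side chain (1R).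

Step 6
Reactants: 16 tertiary alcohol
Product: 18 2-{(1R,2S,3R)-3-hydroxy-1-methyl-3-(propan-2-yl)-2-[(1R)-1-(triethylsilyloxy)-3-(trimethylsilyl)prop-2-yn-1-yl]cyclopentyl}acetaldehyde, via vicinal diol 17 (not isolated)
Conditions: OsO4 (2 mol %), NaIO4, 2,6-lutidine, 1,4-dioxane/H2O 3:1, rt
Reagents that add atoms: osmium tetroxide, O=[Os](=O)(=O)=O; sodium periodate, [Na+].[O-]I(=O)(=O)=O
Why: Lemieux–Johnson oxidative cleavage in which OsO4 dihydroxylates only the terminal alkene (the silylalkyne is inert) and periodate cleaves the diol to the aldehyde, with no stereocentre touched.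

Step 7
Reactants: 18 aldehyde; 19 isopropenylmagnesium bromide
Product: 21 (2RS)-1-{(1R,2S,3R)-3-hydroxy-1-methyl-3-(propan-2-yl)-2-[(1R)-1-(triethylsilyloxy)-3-(trimethylsilyl)prop-2-yn-1-yl]cyclopentyl}-3-methylbut-3-en-2-ol, via bis(bromomagnesium) alkoxide 20 (not isolated)
Conditions: CH2=C(CH3)MgBr (3 equiv), THF, −78 → 0 °C
Reagents that add atoms: none
Why: Grignard 1,2-addition to the unhindered aldehyde (one equivalent is consumed by the tertiary hydroxyl) installs the 1,1-disubstituted alkene, and the uncontrolled new carbinol is erased in step 8.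

Step 8
Reactants: 21 allylic alcohol epimers
Product: 22 1-{(1R,2S,3R)-3-hydroxy-1-methyl-3-(propan-2-yl)-2-[(1R)-1-(triethylsilyloxy)-3-(trimethylsilyl)prop-2-yn-1-yl]cyclopentyl}-3-methylbut-3-en-2-one
Conditions: Dess–Martin periodinane, NaHCO3, CH2Cl2, rt
Reagents that add atoms: none
Why: Dess–Martin oxidation converts both secondary allylic alcohol epimers into one enone under near-neutral conditions, while the tertiary alcohol cannot be oxidised.

Step 9
Reactants: 22 enone
Product: 24 (2S)-1-{(1R,2S,3R)-3-hydroxy-1-methyl-3-(propan-2-yl)-2-[(1R)-1-(triethylsilyloxy)-3-(trimethylsilyl)prop-2-yn-1-yl]cyclopentyl}-3-methylbut-3-en-2-ol, via catechol borate ester 23 (not isolated)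
Conditions: (R)-2-methyl-CBS-oxazaborolidine (20 mol %), catecholborane, toluene, −78 °C; then MeOH, aq. NaOH
Reagents that add atoms: none
Why: Corey–Bakshi–Shibata reduction in which the (R)-oxazaborolidine treats the α-branched isopropenyl group as the large substituent and delivers hydride under reagent control to give the (2S) allylic alcohol, remote from the ring stereocentres.

Step 10
Reactants: 24 (2S) allylic alcohol
Product: 25 (2S)-1-{(1R,2S,3R)-3-hydroxy-1-methyl-3-(propan-2-yl)-2-[(1R)-1-(triethylsilyloxy)prop-2-yn-1-yl]cyclopentyl}-3-methylbut-3-en-2-ol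
Conditions: K2CO3, MeOH, rt
Reagents that add atoms: none
Why: Base-catalysed methanolysis of the alkynyl C–Si bond frees the terminal alkyne, while the secondary triethylsilyl ether is stable to these conditions.

Step 11
Reactants: 25 terminal alkyne
Product: 26 (2S)-1-{(1R,2S,3R)-3-hydroxy-1-methyl-3-(propan-2-yl)-2-[(1S)-1-(triethylsilyloxy)prop-2-en-1-yl]cyclopentyl}-3-methylbut-3-en-2-ol
Conditions: H2 (1 atm), Pd/CaCO3 poisoned with Pb(OAc)2 (Lindlar catalyst), quinoline, EtOAc, rt
Reagents that add atoms: none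
Why: Lindlar semi-hydrogenation reduces the terminal alkyne to the vinyl group and stops there, leaving the 1,1-disubstituted alkene intact (the carbinol descriptor changes from R to S only because the CIP priorities change).

Step 12
Reactants: 26 diene
Product: 27 (3R,3aS,4S,7S,8aR)-6,8a-dimethyl-3-(propan-2-yl)-4-(triethylsilyloxy)-1,2,3,3a,4,7,8,8a-octahydroazulene-3,7-diol
Conditions: second-generation Grubbs catalyst RuCl2(=CHPh)(H2IMes)(PCy3) (10 mol %), CH2Cl2 (5 mM), 40 °C
Reagents that add atoms: none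
Why: Ring-closing metathesis of the vinyl and isopropenyl groups closes the seven-membered ring as its trisubstituted alkene with loss of ethene, helped by the free allylic hydroxyl, and the trans ring fusion already fixed on the cyclopentane is carried over unchanged.

Step 13
Reactants: 27 bicyclic diol
Product: 28 (3R,3aS,4S,7S,8aR)-7-[tert-butyl(dimethyl)silyl]oxy-6,8a-dimethyl-3-(propan-2-yl)-4-(triethylsilyloxy)-1,2,3,3a,4,7,8,8a-octahydroazulen-3-ol
Conditions: TBSCl, imidazole, DMF, rt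
Reagents that add atoms: tert-butyldimethylsilyl chloride, CC(C)(C)[Si](C)(C)Cl
Why: Silyl ether formation with TBSCl and imidazole is selective for the secondary allylic hydroxyl over the hindered tertiary one.

Step 14
Reactants: 28 bis-silyl ether
Product: 29 (3R,3aS,4S,7S,8aR)-7-[tert-butyl(dimethyl)silyl]oxy-6,8a-dimethyl-3-(propan-2-yl)-1,2,3,3a,4,7,8,8a-octahydroazulene-3,4-diol
Conditions: PPTS, MeOH/CH2Cl2, 0 °C
Reagents that add atoms: none
Why: Mild acid-catalysed methanolysis removes the triethylsilyl ether far faster than the tert-butyldimethylsilyl ether, freeing only the hydroxyl that will carry the ester.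

Step 15
Reactants: 30 vanillic acid
Product: 32 4-[tert-butyl(dimethyl)silyl]oxy-3-methoxybenzoic acid, via bis-silylated vanillic acid 31 (not isolated)
Conditions: TBSCl (2.5 equiv), imidazole, DMF, rt; then AcOH/THF/H2O 3:1:1, rt
Reagents that add atoms: tert-butyldimethylsilyl chloride, CC(C)(C)[Si](C)(C)Cl
Why: Bis-silylation followed by selective hydrolysis of the labile silyl ester leaves the phenol protected as its silyl ether.

Step 16
Reactants: 29 bicyclic diol; 32 silyl-protected vanillic acid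
Product: 34 (3R,3aS,4S,7S,8aR)-7-[tert-butyl(dimethyl)silyl]oxy-3-hydroxy-6,8a-dimethyl-3-(propan-2-yl)-1,2,3,3a,4,7,8,8a-octahydroazulen-4-yl 4-[tert-butyl(dimethyl)silyl]oxy-3-methoxybenzoate, via mixed anhydride 33 (not isolated)
Conditions: 2,4,6-Cl3C6H2COCl, Et3N, THF, rt; then 29, DMAP, toluene, rt → 40 °C
Reagents that add atoms: none
Why: Yamaguchi esterification through the mixed anhydride with DMAP acyl transfer acylates the secondary allylic hydroxyl with retention, while the tertiary hydroxyl is too hindered to react.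

Step 17
Reactants: 34 bis-silylated ester
Product: 35 (3R,3aS,4S,7S,8aR)-3,7-dihydroxy-6,8a-dimethyl-3-(propan-2-yl)-1,2,3,3a,4,7,8,8a-octahydroazulen-4-yl 4-hydroxy-3-methoxybenzoate
Conditions: HF·pyridine, pyridine, THF, 0 °C → rt
Reagents that add atoms: none
Why: Fluoride-mediated desilylation with buffered HF·pyridine cleaves the allylic and the aryl silyl ethers without touching the allylic benzoate or the tertiary alcohol, giving the target.

## Compound list

1 | 3-ethoxycyclopent-2-en-1-one | CCOC1=CC(=O)CC1 | starting material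
2 | allylmagnesium bromide | C=CC[Mg]Br | starting material
3 | bromomagnesium 3-ethoxy-1-(prop-2-en-1-yl)cyclopent-2-en-1-olate (racemic) | CCOC1=CC(CC=C)(O[Mg]Br)CC1 | intermediate
4 | 3-(prop-2-en-1-yl)cyclopent-2-en-1-one | C=CCC1=CC(=O)CC1 | intermediate
5 | trimethylaluminium | C[Al](C)C | starting material
6 | dimethylaluminium (3R)-3-methyl-3-(prop-2-en-1-yl)cyclopent-1-en-1-olate | C[Al](C)OC1=C[C@@](C)(CC=C)CC1 | intermediate
7 | triethyl{[(3R)-3-methyl-3-(prop-2-en-1-yl)cyclopent-1-en-1-yl]oxy}silane | CC[Si](CC)(CC)OC1=C[C@@](C)(CC=C)CC1 | intermediate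
8 | 3-(trimethylsilyl)prop-2-ynal | C[Si](C)(C)C#CC=O | starting material
9 | lithium (3R)-3-methyl-3-(prop-2-en-1-yl)cyclopent-1-en-1-olate | [Li]OC1=C[C@@](C)(CC=C)CC1 | intermediate
10 | dibutyl{[(3R)-3-methyl-3-(prop-2-en-1-yl)cyclopent-1-en-1-yl]oxy}borane | CCCCB(CCCC)OC1=C[C@@](C)(CC=C)CC1 | intermediate
11 | (2S,3R)-2-[(1R)-1-[(dibutylboranyl)oxy]-3-(trimethylsilyl)prop-2-yn-1-yl]-3-methyl-3-(prop-2-en-1-yl)cyclopentan-1-one | C[Si](C)(C)C#C[C@H](OB(CCCC)CCCC)[C@H]1C(=O)CC[C@]1(C)CC=C | intermediate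
12 | (2S,3R)-2-[(1R)-1-hydroxy-3-(trimethylsilyl)prop-2-yn-1-yl]-3-methyl-3-(prop-2-en-1-yl)cyclopentan-1-one | C[Si](C)(C)C#C[C@H](O)[C@H]1C(=O)CC[C@]1(C)CC=C | intermediate
13 | (2S,3R)-3-methyl-3-(prop-2-en-1-yl)-2-[(1R)-1-(triethylsilyloxy)-3-(trimethylsilyl)prop-2-yn-1-yl]cyclopentan-1-one | C[Si](C)(C)C#C[C@H](O[Si](CC)(CC)CC)[C@H]1C(=O)CC[C@]1(C)CC=C | intermediate
14 | isopropylmagnesium chloride | CC(C)[Mg]Cl | starting material
15 | chloromagnesium (1R,2S,3R)-3-methyl-1-(propan-2-yl)-3-(prop-2-en-1-yl)-2-[(1R)-1-(triethylsilyloxy)-3-(trimethylsilyl)prop-2-yn-1-yl]cyclopentan-1-olate | C[Si](C)(C)C#C[C@H](O[Si](CC)(CC)CC)[C@H]1[C@](O[Mg]Cl)(C(C)C)CC[C@]1(C)CC=C | intermediate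
16 | (1R,2S,3R)-3-methyl-1-(propan-2-yl)-3-(prop-2-en-1-yl)-2-[(1R)-1-(triethylsilyloxy)-3-(trimethylsilyl)prop-2-yn-1-yl]cyclopentan-1-ol | C[Si](C)(C)C#C[C@H](O[Si](CC)(CC)CC)[C@H]1[C@](O)(C(C)C)CC[C@]1(C)CC=C | intermediate
17 | 3-{(1R,2S,3R)-3-hydroxy-1-methyl-3-(propan-2-yl)-2-[(1R)-1-(triethylsilyloxy)-3-(trimethylsilyl)prop-2-yn-1-yl]cyclopentyl}propane-1,2-diol (C2 epimer pair) | C[Si](C)(C)C#C[C@H](O[Si](CC)(CC)CC)[C@H]1[C@](O)(C(C)C)CC[C@]1(C)CC(O)CO | intermediate
18 | 2-{(1R,2S,3R)-3-hydroxy-1-methyl-3-(propan-2-yl)-2-[(1R)-1-(triethylsilyloxy)-3-(trimethylsilyl)prop-2-yn-1-yl]cyclopentyl}acetaldehyde | C[Si](C)(C)C#C[C@H](O[Si](CC)(CC)CC)[C@H]1[C@](O)(C(C)C)CC[C@]1(C)CC=O | intermediate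
19 | isopropenylmagnesium bromide (prop-1-en-2-ylmagnesium bromide) | CC(=C)[Mg]Br | starting material
20 | bis(bromomagnesium) dialkoxide of 21 | C[Si](C)(C)C#C[C@H](O[Si](CC)(CC)CC)[C@H]1[C@](O[Mg]Br)(C(C)C)CC[C@]1(C)CC(O[Mg]Br)C(C)=C | intermediate
21 | (2RS)-1-{(1R,2S,3R)-3-hydroxy-1-methyl-3-(propan-2-yl)-2-[(1R)-1-(triethylsilyloxy)-3-(trimethylsilyl)prop-2-yn-1-yl]cyclopentyl}-3-methylbut-3-en-2-ol | C[Si](C)(C)C#C[C@H](O[Si](CC)(CC)CC)[C@H]1[C@](O)(C(C)C)CC[C@]1(C)CC(O)C(C)=C | intermediate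
22 | 1-{(1R,2S,3R)-3-hydroxy-1-methyl-3-(propan-2-yl)-2-[(1R)-1-(triethylsilyloxy)-3-(trimethylsilyl)prop-2-yn-1-yl]cyclopentyl}-3-methylbut-3-en-2-one | C[Si](C)(C)C#C[C@H](O[Si](CC)(CC)CC)[C@H]1[C@](O)(C(C)C)CC[C@]1(C)CC(=O)C(C)=C | intermediate
23 | 2-{[(2S)-1-{(1R,2S,3R)-3-hydroxy-1-methyl-3-(propan-2-yl)-2-[(1R)-1-(triethylsilyloxy)-3-(trimethylsilyl)prop-2-yn-1-yl]cyclopentyl}-3-methylbut-3-en-2-yl]oxy}-1,3,2-benzodioxaborole | C[Si](C)(C)C#C[C@H](O[Si](CC)(CC)CC)[C@H]1[C@](O)(C(C)C)CC[C@]1(C)C[C@H](OB2Oc3ccccc3O2)C(C)=C | intermediate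
24 | (2S)-1-{(1R,2S,3R)-3-hydroxy-1-methyl-3-(propan-2-yl)-2-[(1R)-1-(triethylsilyloxy)-3-(trimethylsilyl)prop-2-yn-1-yl]cyclopentyl}-3-methylbut-3-en-2-ol | C[Si](C)(C)C#C[C@H](O[Si](CC)(CC)CC)[C@H]1[C@](O)(C(C)C)CC[C@]1(C)C[C@H](O)C(C)=C | intermediate
25 | (2S)-1-{(1R,2S,3R)-3-hydroxy-1-methyl-3-(propan-2-yl)-2-[(1R)-1-(triethylsilyloxy)prop-2-yn-1-yl]cyclopentyl}-3-methylbut-3-en-2-ol | C#C[C@H](O[Si](CC)(CC)CC)[C@H]1[C@](O)(C(C)C)CC[C@]1(C)C[C@H](O)C(C)=C | intermediate
26 | (2S)-1-{(1R,2S,3R)-3-hydroxy-1-methyl-3-(propan-2-yl)-2-[(1S)-1-(triethylsilyloxy)prop-2-en-1-yl]cyclopentyl}-3-methylbut-3-en-2-ol | C=C[C@H](O[Si](CC)(CC)CC)[C@H]1[C@](O)(C(C)C)CC[C@]1(C)C[C@H](O)C(C)=C | intermediate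
27 | (3R,3aS,4S,7S,8aR)-6,8a-dimethyl-3-(propan-2-yl)-4-(triethylsilyloxy)-1,2,3,3a,4,7,8,8a-octahydroazulene-3,7-diol | CC[Si](CC)(CC)O[C@H]1C=C(C)[C@@H](O)C[C@@]2(C)CC[C@@](O)(C(C)C)[C@H]12 | intermediate
28 | (3R,3aS,4S,7S,8aR)-7-[tert-butyl(dimethyl)silyl]oxy-6,8a-dimethyl-3-(propan-2-yl)-4-(triethylsilyloxy)-1,2,3,3a,4,7,8,8a-octahydroazulen-3-ol | CC[Si](CC)(CC)O[C@H]1C=C(C)[C@@H](O[Si](C)(C)C(C)(C)C)C[C@@]2(C)CC[C@@](O)(C(C)C)[C@H]12 | intermediate
29 | (3R,3aS,4S,7S,8aR)-7-[tert-butyl(dimethyl)silyl]oxy-6,8a-dimethyl-3-(propan-2-yl)-1,2,3,3a,4,7,8,8a-octahydroazulene-3,4-diol | O[C@H]1C=C(C)[C@@H](O[Si](C)(C)C(C)(C)C)C[C@@]2(C)CC[C@@](O)(C(C)C)[C@H]12 | intermediate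
30 | vanillic acid (4-hydroxy-3-methoxybenzoic acid) | COc1cc(C(=O)O)ccc1O | starting material
31 | tert-butyldimethylsilyl 4-[tert-butyl(dimethyl)silyl]oxy-3-methoxybenzoate | COc1cc(C(=O)O[Si](C)(C)C(C)(C)C)ccc1O[Si](C)(C)C(C)(C)C | intermediate
32 | 4-[tert-butyl(dimethyl)silyl]oxy-3-methoxybenzoic acid | COc1cc(C(=O)O)ccc1O[Si](C)(C)C(C)(C)C | intermediate
33 | 4-[tert-butyl(dimethyl)silyl]oxy-3-methoxybenzoic 2,4,6-trichlorobenzoic anhydride | COc1cc(C(=O)OC(=O)c2c(Cl)cc(Cl)cc2Cl)ccc1O[Si](C)(C)C(C)(C)C | intermediate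
34 | (3R,3aS,4S,7S,8aR)-7-[tert-butyl(dimethyl)silyl]oxy-3-hydroxy-6,8a-dimethyl-3-(propan-2-yl)-1,2,3,3a,4,7,8,8a-octahydroazulen-4-yl 4-[tert-butyl(dimethyl)silyl]oxy-3-methoxybenzoate | COc1cc(C(=O)O[C@H]2C=C(C)[C@@H](O[Si](C)(C)C(C)(C)C)C[C@@]3(C)CC[C@@](O)(C(C)C)[C@H]23)ccc1O[Si](C)(C)C(C)(C)C | intermediate
35 | (3R,3aS,4S,7S,8aR)-3,7-dihydroxy-6,8a-dimethyl-3-(propan-2-yl)-1,2,3,3a,4,7,8,8a-octahydroazulen-4-yl 4-hydroxy-3-methoxybenzoate | COc1cc(C(=O)O[C@H]2C=C(C)[C@@H](O)C[C@@]3(C)CC[C@@](O)(C(C)C)[C@H]23)ccc1O | target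

## Step count and weak points

Total: 17 steps. Longest linear sequence: 16 steps (steps 1 to 14, then 16 and 17); step 15 is a one-step side branch.

**Step 3 (aldol).** The alkynyl aldehyde is small, so the anti/syn ratio at the carbinol may be modest, and the face selectivity rests only on allyl being larger than methyl. The ring epimer from attack syn to allyl is removed by chromatography at 12 or 13. The fallback sets the carbinol by a reagent-controlled ynone reduction instead of by the aldol. It sets out from 16, carried through steps 4 and 5 as the carbinol epimer pair, and comes back at 16 as a single epimer. PPTS in MeOH removes the triethylsilyl group to give (1R,2S,3R)-2-[(1R)-1-hydroxy-3-(trimethylsilyl)prop-2-yn-1-yl]-3-methyl-1-(propan-2-yl)-3-(prop-2-en-1-yl)cyclopentan-1-ol F6 together with its carbinol epimer. Dess–Martin oxidation converges both on 1-[(1R,2R,5R)-2-hydroxy-5-methyl-2-(propan-2-yl)-5-(prop-2-en-1-yl)cyclopentyl]-3-(trimethylsilyl)prop-2-yn-1-one F7. Noyori transfer hydrogenation with Ru[(R,R)-TsDPEN](p-cymene) in i-PrOH returns F6 as one epimer, because the alkynyl group takes the place of the aryl group in the catalyst model and the (R,R) catalyst gives the (R) propargylic alcohol. TESCl and imidazole then silylate only the secondary hydroxyl to give 16.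

**Step 2 (asymmetric conjugate addition).** The enantioselectivity of methyl addition to a five-membered β-substituted enone is ligand dependent, and the enolate must be trapped on oxygen. The main route already upgrades a modest ee, because the reagent-controlled step 9 turns the minor enantiomer series into a separable diastereomer. The fallback builds the quaternary methyl from a cyclopropane; it sets out from 4 and comes back at 7.
- Luche reduction (NaBH4, CeCl3·7H2O, MeOH) gives racemic 3-(prop-2-en-1-yl)cyclopent-2-en-1-ol F1.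
- Lipase-catalysed acetylation (Burkholderia cepacia lipase, vinyl acetate) converts the (R) alcohol, as the Kazlauskas rule predicts, into (1R)-3-(prop-2-en-1-yl)cyclopent-2-en-1-yl acetate F3 and leaves (1S)-3-(prop-2-en-1-yl)cyclopent-2-en-1-ol F2.
- Hydroxyl-directed Simmons–Smith cyclopropanation (Et2Zn, CH2I2, CH2Cl2, −20 °C) adds CH2 syn to the hydroxyl, faster than to the isolated allyl alkene, giving (1R,2S,5R)-5-(prop-2-en-1-yl)bicyclo[3.1.0]hexan-2-ol F4.
- Dess–Martin oxidation gives (1R,5R)-5-(prop-2-en-1-yl)bicyclo[3.1.0]hexan-2-one F5.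
- Li in NH3/THF at −78 °C cleaves the external cyclopropane bond that overlaps with the carbonyl π system. The CH2 becomes the quaternary methyl group on the face the hydroxyl once occupied, and the lithium enolate 9 is left regiospecifically; Et3SiCl and Et3N silylate it to 7.

**Step 9 (CBS reduction).** The small substituent of the ketone is a neopentyl-type CH2, so its differentiation from the isopropenyl group, and with it the diastereoselectivity, may be lower than usual. The fallback drops the oxidation and reduction and uses separation plus inversion; it sets out from 21 and comes back at 25. The epimers of 21 are separated by chromatography, and the (2S) epimer is 24 itself. The other epimer, (2R)-1-{(1R,2S,3R)-3-hydroxy-1-methyl-3-(propan-2-yl)-2-[(1R)-1-(triethylsilyloxy)-3-(trimethylsilyl)prop-2-yn-1-yl]cyclopentyl}-3-methylbut-3-en-2-ol F8, is inverted by a Mitsunobu reaction (4-nitrobenzoic acid, PPh3, DIAD, toluene, 0 °C). This gives (2S)-1-{(1R,2S,3R)-3-hydroxy-1-methyl-3-(propan-2-yl)-2-[(1R)-1-(triethylsilyloxy)-3-(trimethylsilyl)prop-2-yn-1-yl]cyclopentyl}-3-methylbut-3-en-2-yl 4-nitrobenzoate F9. K2CO3 in MeOH then cleaves the ester and the alkynyl silyl group in one operation to give 25, and 24 from the separation joins it after step 10.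

## Further compounds

F1 | step 2 | racemic 3-(prop-2-en-1-yl)cyclopent-2-en-1-ol | OC1C=C(CC=C)CC1
F2 | step 2 | (1S)-3-(prop-2-en-1-yl)cyclopent-2-en-1-ol | O[C@@H]1C=C(CC=C)CC1
F3 | step 2 | (1R)-3-(prop-2-en-1-yl)cyclopent-2-en-1-yl acetate | CC(=O)O[C@H]1C=C(CC=C)CC1
F4 | step 2 | (1R,2S,5R)-5-(prop-2-en-1-yl)bicyclo[3.1.0]hexan-2-ol | O[C@@H]1[C@@H]2C[C@]2(CC=C)CC1
F5 | step 2 | (1R,5R)-5-(prop-2-en-1-yl)bicyclo[3.1.0]hexan-2-one | O=C1[C@@H]2C[C@]2(CC=C)CC1
F6 | step 3 | (1R,2S,3R)-2-[(1R)-1-hydroxy-3-(trimethylsilyl)prop-2-yn-1-yl]-3-methyl-1-(propan-2-yl)-3-(prop-2-en-1-yl)cyclopentan-1-ol | C[Si](C)(C)C#C[C@H](O)[C@H]1[C@](O)(C(C)C)CC[C@]1(C)CC=C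
F7 | step 3 | 1-[(1R,2R,5R)-2-hydroxy-5-methyl-2-(propan-2-yl)-5-(prop-2-en-1-yl)cyclopentyl]-3-(trimethylsilyl)prop-2-yn-1-one | C[Si](C)(C)C#CC(=O)[C@H]1[C@](O)(C(C)C)CC[C@]1(C)CC=C
F8 | step 9 | (2R)-1-{(1R,2S,3R)-3-hydroxy-1-methyl-3-(propan-2-yl)-2-[(1R)-1-(triethylsilyloxy)-3-(trimethylsilyl)prop-2-yn-1-yl]cyclopentyl}-3-methylbut-3-en-2-ol | C[Si](C)(C)C#C[C@H](O[Si](CC)(CC)CC)[C@H]1[C@](O)(C(C)C)CC[C@]1(C)C[C@@H](O)C(C)=C
F9 | step 9 | (2S)-1-{(1R,2S,3R)-3-hydroxy-1-methyl-3-(propan-2-yl)-2-[(1R)-1-(triethylsilyloxy)-3-(trimethylsilyl)prop-2-yn-1-yl]cyclopentyl}-3-methylbut-3-en-2-yl 4-nitrobenzoate | C[Si](C)(C)C#C[C@H](O[Si](CC)(CC)CC)[C@H]1[C@](O)(C(C)C)CC[C@]1(C)C[C@H](OC(=O)c2ccc(cc2)[N+](=O)[O-])C(C)=C
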